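Ring A is built last, on the finished and protected ring B. Its six contiguous carbons, C(CH2Ar), C(OH), C(CH3), C(O), C(acyl) and C(O), are divided into the four ring carbons of a 3-alkoxy-4-(ring B-methyl)cyclobutenone and the two sp carbons of 1-(triisopropylsilyloxy)propyne. A single neutral thermal cascade (vinylketene formation, [2+2] addition, second ring opening, six-electron closure) forms two C–C bonds, closes the benzene ring and sets OH, CH3 and two differently protected oxygens in place, leaving one ring CH for the butanoyl group. The precursor is racemic cyclobutenone 19, obtained from a ring B 3-arylpropanoic acid by ketene–alkoxyacetylene cycloaddition.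

Key step: step 9

Remarks on the chemistry:
- ArB = 2,4-bis(benzyloxy)-6-methoxy-5-methyl-3-propanoylphenyl (protected ring B).
- The enol-ether oxygen of the cyclobutenone is carried as a benzyl ether, not an ethyl ether. An ethyl ether at that position would have to be cleaved by a chelating Lewis acid after the other ortho-OH of the new butanoyl ketone is already free, so the chelate would sit on the wrong side, and the ring B methyl ether would compete. With benzyl, all three protecting groups leave in one neutral hydrogenolysis.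
- Compounds 5, 19, 25 and 27 are racemic and drawn as one enantiomer; the target has no stereocentre.

Step 1
Reactants: 1 2-methylbenzene-1,3,5-triol (2-methylphloroglucinol); 2 propanoyl chloride
Product: 3 1-(2,4,6-trihydroxy-3-methylphenyl)propan-1-one
Conditions: AlCl3 (3 equiv), PhNO2/CH2Cl2, 0 °C → rt; aq. HCl
Reagents that add atoms: none
Why: Friedel–Crafts acylation at one of the two equivalent, strongly activated free carbons of the symmetrical triol; the AlCl3-chelated acyl group deactivates the ring against a second acylation.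

Step 2
Reactants: 3 1-(2,4,6-trihydroxy-3-methylphenyl)propan-1-one
Product: 4 1-(2,6-dihydroxy-4-methoxy-3-methylphenyl)propan-1-one
Conditions: Me2SO4 (1.0 equiv), K2CO3 (1.1 equiv), acetone, rt
Reagents that add atoms: dimethyl sulfate, COS(=O)(=O)OC
Why: Williamson-type O-methylation under weak base should go to the 4-OH, which is para to the ketone, is the most acidic hydroxyl and can never be hydrogen-bonded to the carbonyl oxygen; one equivalent of reagent limits over-alkylation.

Step 3
Reactants: 4 1-(2,6-dihydroxy-4-methoxy-3-methylphenyl)propan-1-one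
Product: 6 2,4-dihydroxy-6-methoxy-5-methyl-3-propanoylbenzaldehyde, via chloro(methoxy)methyl arene 5 (not isolated)
Conditions: Cl2CHOMe (1.5 equiv), TiCl4 (3 equiv), CH2Cl2, −10 °C → rt; then 1 M HCl
Reagents that add atoms: dichloromethyl methyl ether, COC(Cl)Cl; water, O
Why: Rieche formylation: the only free ring carbon (between OMe and OH, para to the second OH) attacks the TiCl4-activated chloromethyl oxocarbenium ion and the α-chloro ether is hydrolysed on acidic work-up; no amide-type formylating agent is present that could condense with the o-hydroxy ethyl ketone.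

Step 4
Reactants: 6 2,4-dihydroxy-6-methoxy-5-methyl-3-propanoylbenzaldehyde
Product: 7 2,4-bis(benzyloxy)-6-methoxy-5-methyl-3-propanoylbenzaldehyde (ArB-CHO)
Conditions: BnBr (2.5 equiv), K2CO3 (3 equiv), cat. Bu4NI, DMF, 60 °C
Reagents that add atoms: benzyl bromide, BrCc1ccccc1
Why: Double Williamson O-benzylation: warm K2CO3/DMF deprotonates both chelated phenols, and because every ring carbon is substituted only O-alkylation is possible.

Step 5
Reactants: 7 2,4-bis(benzyloxy)-6-methoxy-5-methyl-3-propanoylbenzaldehyde; 8 2,2-dimethyl-1,3-dioxane-4,6-dione (Meldrum's acid)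
Product: 11 3-ArB-propanoic acid, via arylidene Meldrum's acid 9 (not isolated), via benzyl Meldrum's acid 10 (not isolated)
Conditions: 8 (1.1 equiv), HCO2H/Et3N (5:2), 95 °C; then aq. HCl
Reagents that add atoms: water, O
Why: One-pot Knoevenagel condensation, conjugate hydride transfer from formate to the highly electrophilic arylidene Meldrum's acid, then hydrolytic ring opening and decarboxylation should give the 3-arylpropanoic acid directly; benzyl ethers and the hindered aryl ketone are inert to formate without a metal catalyst.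

Step 6
Reactants: 12 benzyl alcohol; 13 trichloroethylene
Product: 16 benzyl ethynyl ether [(ethynyloxy)methyl]benzene, via dichlorovinyl ether 14 (not isolated), via lithium benzyloxyacetylide 15 (not isolated)
Conditions: KH, THF, 0 °C; Cl2C=CHCl, −50 °C → rt; n-BuLi (2.5 equiv), −78 → −40 °C; H2O, −78 °C; used cold as a solution
Reagents that add atoms: none
Why: Potassium benzyloxide adds to dichloroacetylene formed in situ from trichloroethylene, and n-BuLi converts the resulting dichlorovinyl ether by dehydrochlorination and chlorine–lithium exchange into the lithium alkoxyacetylide, which is protonated (the standard trichloroethylene route to alkynyl ethers); the product is kept cold because benzyl alkynyl ethers rearrange on warming.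

Step 7
Reactants: 11 3-ArB-propanoic acid; 16 benzyl ethynyl ether
Product: 19 rac-3-(benzyloxy)-4-(ArB-methyl)cyclobut-2-en-1-one, via acid chloride 17 (not isolated), via ketene 18 (not isolated)
Conditions: (COCl)2, cat. DMF, CH2Cl2, 0 °C → rt, evaporate; then slow addition to 16 (3 equiv), Et3N (1.5 equiv), CH2Cl2, 0 °C → rt
Reagents that add atoms: none
Why: Et3N dehydrochlorinates the acid chloride to the monosubstituted ketene, which the excess electron-rich alkoxyacetylene traps in a [2+2] cycloaddition with the nucleophilic alkyne CH bonding to the ketene carbonyl carbon, giving the 3-alkoxy-4-substituted cyclobutenone; the new stereocentre is formed without control (racemate), which is irrelevant because that carbon becomes aromatic in step 9.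

Step 8
Reactants: 20 propyne
Product: 23 1-(triisopropylsilyloxy)prop-1-yne, via propynyllithium 21 (not isolated), via lithium propynolate 22 (not isolated)
Conditions: n-BuLi, THF, −78 °C; t-BuOOLi (from t-BuOOH and LiN(SiMe3)2, THF, −78 °C), −78 → 0 °C; i-Pr3SiOTf, −78 → 0 °C
Reagents that add atoms: tert-butyl hydroperoxide, CC(C)(C)OO; triisopropylsilyl trifluoromethanesulfonate, CC(C)[Si](OS(=O)(=O)C(F)(F)F)(C(C)C)C(C)C
Why: Electrophilic oxygen transfer from lithium tert-butyl peroxide to the lithium acetylide gives the lithium ynolate, which the bulky silyl triflate traps on oxygen and not on carbon to give the thermally robust silyl ynol ether.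

Step 9
Reactants: 19 rac-3-(benzyloxy)-4-(ArB-methyl)cyclobut-2-en-1-one; 23 1-(triisopropylsilyloxy)prop-1-yne
Product: 28 2-(ArB-methyl)-3-(benzyloxy)-6-methyl-5-(triisopropylsilyloxy)phenol, via vinylketene 24 (not isolated), via vinylcyclobutenone 25 (not isolated), via dienylketene 26 (not isolated), via cyclohexadienone 27 (not isolated)
Conditions: 23 (2 equiv), PhMe, 80 °C, then 110 °C
Reagents that add atoms: none
Why: Thermal four-electron conrotatory opening of 19 (CH2ArB turning outward) gives vinylketene 24, whose ketene carbon is attacked by the nucleophilic CH3-bearing carbon of ynol ether 23 in a regioselective [2+2] addition to give vinylcyclobutenone 25; a second four-electron opening gives dienylketene 26, which closes ring A by thermal six-electron disrotatory electrocyclisation (bond between the ketene carbon and the terminus bearing CH2ArB) to dienone 27, and enolisation gives phenol 28. The closest known reaction type is the Danheiser benzannulation of a cyclobutenone with a siloxyalkyne. No stereocentre is created, since the single sp3 centre of racemic 19 becomes an aromatic carbon. The only selectivity needed is the regiochemistry of the [2+2] event, and it is secured by the polarisation of the ynol ether: oxygen lone-pair donation makes the CH3-bearing carbon the nucleophile that bonds to the electrophilic C=O carbon of the ketene, so CH3 ends up next to the new OH and OSi next to the ring CH. The cascade needs no acid or base, so the benzyl ethers, the ring B ketone and the diarylmethane link are not stressed, and the excess of 23 suppresses ketene self-condensation and acylation of the hindered product phenol.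

Step 10
Reactants: 28 2-(ArB-methyl)-3-(benzyloxy)-6-methyl-5-(triisopropylsilyloxy)phenol
Product: 29 4-(ArB-methyl)-5-(benzyloxy)-2-methylbenzene-1,3-diol
Conditions: Bu4NF (1.2 equiv), AcOH (1.2 equiv), THF, 0 °C
Reagents that add atoms: none
Why: Fluoride-induced cleavage of the aryl silyl ether; acetic acid protonates the electron-rich phenoxide at once, and benzyl ethers and the ketone are untouched.

Step 11
Reactants: 29 4-(ArB-methyl)-5-(benzyloxy)-2-methylbenzene-1,3-diol; 30 butanoyl chloride
Product: 31 1-[3-(ArB-methyl)-2-(benzyloxy)-4,6-dihydroxy-5-methylphenyl]butan-1-one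
Conditions: TiCl4 (3 equiv), CH2Cl2, −40 °C; 30 (1.2 equiv), −40 → 0 °C; aq. HCl
Reagents that add atoms: none
Why: Friedel–Crafts acylation directed by the titanium phenoxide: the only unsubstituted ring A carbon lies ortho to the freed OH, ortho to OBn and para to the second OH and is by far the most nucleophilic site, the fully substituted ring B cannot react, and any benzyl ether lost to the Lewis acid after C-acylation does not matter because step 12 removes all three.

Step 12
Reactants: 31 1-[3-(ArB-methyl)-2-(benzyloxy)-4,6-dihydroxy-5-methylphenyl]butan-1-one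
Product: 32 1-[3-[(2,4-dihydroxy-6-methoxy-5-methyl-3-propanoylphenyl)methyl]-2,4,6-trihydroxy-5-methylphenyl]butan-1-one (target)
Conditions: H2 (1 atm), 10% Pd/C, EtOAc/MeOH, rt
Reagents that add atoms: none
Why: Catalytic hydrogenolysis cleaves the three aryl benzyl ethers under neutral conditions and leaves the aryl methyl ether, the two hydrogen-bonded aryl ketones and the diarylmethane link untouched.

Compound list
1 | 2-methylbenzene-1,3,5-triol | Cc1c(O)cc(O)cc1O | starting material
2 | propanoyl chloride | CCC(=O)Cl | starting material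
3 | 1-(2,4,6-trihydroxy-3-methylphenyl)propan-1-one | CCC(=O)c1c(O)cc(O)c(C)c1O | intermediate
4 | 1-(2,6-dihydroxy-4-methoxy-3-methylphenyl)propan-1-one | CCC(=O)c1c(O)cc(OC)c(C)c1O | intermediate
5 | 1-[3-[chloro(methoxy)methyl]-2,6-dihydroxy-4-methoxy-5-methylphenyl]propan-1-one (racemic, not isolated) | CCC(=O)c1c(O)c([C@H](Cl)OC)c(OC)c(C)c1O | intermediate
6 | 2,4-dihydroxy-6-methoxy-5-methyl-3-propanoylbenzaldehyde | CCC(=O)c1c(O)c(C=O)c(OC)c(C)c1O | intermediate
7 | 2,4-bis(benzyloxy)-6-methoxy-5-methyl-3-propanoylbenzaldehyde | CCC(=O)c1c(OCc2ccccc2)c(C=O)c(OC)c(C)c1OCc1ccccc1 | intermediate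
8 | 2,2-dimethyl-1,3-dioxane-4,6-dione (Meldrum's acid) | CC1(C)OC(=O)CC(=O)O1 | starting material
9 | 5-(ArB-methylidene)-2,2-dimethyl-1,3-dioxane-4,6-dione (not isolated) | CCC(=O)c1c(OCc2ccccc2)c(C=C2C(=O)OC(C)(C)OC2=O)c(OC)c(C)c1OCc1ccccc1 | intermediate
10 | 5-(ArB-methyl)-2,2-dimethyl-1,3-dioxane-4,6-dione (not isolated) | CCC(=O)c1c(OCc2ccccc2)c(CC2C(=O)OC(C)(C)OC2=O)c(OC)c(C)c1OCc1ccccc1 | intermediate
11 | 3-[2,4-bis(benzyloxy)-6-methoxy-5-methyl-3-propanoylphenyl]propanoic acid | CCC(=O)c1c(OCc2ccccc2)c(CCC(=O)O)c(OC)c(C)c1OCc1ccccc1 | intermediate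
12 | benzyl alcohol | OCc1ccccc1 | starting material
13 | trichloroethylene | ClC=C(Cl)Cl | starting material
14 | benzyl (E)-1,2-dichlorovinyl ether (not isolated) | Cl/C=C(/Cl)OCc1ccccc1 | intermediate
15 | lithium benzyloxyacetylide (not isolated) | [Li]C#COCc1ccccc1 | intermediate
16 | benzyl ethynyl ether | C#COCc1ccccc1 | intermediate
17 | 3-ArB-propanoyl chloride (not isolated) | CCC(=O)c1c(OCc2ccccc2)c(CCC(=O)Cl)c(OC)c(C)c1OCc1ccccc1 | intermediate
18 | 4-ArB-but-1-en-1-one, the (ArB-methyl)ketene (not isolated) | CCC(=O)c1c(OCc2ccccc2)c(CC=C=O)c(OC)c(C)c1OCc1ccccc1 | intermediate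
19 | rac-3-(benzyloxy)-4-(ArB-methyl)cyclobut-2-en-1-one | CCC(=O)c1c(OCc2ccccc2)c(C[C@H]2C(=O)C=C2OCc2ccccc2)c(OC)c(C)c1OCc1ccccc1 | intermediate
20 | propyne | CC#C | starting material
21 | prop-1-ynyllithium (not isolated) | CC#C[Li] | intermediate
22 | lithium prop-1-yn-1-olate (not isolated) | CC#C[O-].[Li+] | intermediate
23 | 1-(triisopropylsilyloxy)prop-1-yne | CC#CO[Si](C(C)C)(C(C)C)C(C)C | intermediate
24 | (3Z)-5-ArB-3-(benzyloxy)penta-1,3-dien-1-one, vinylketene (not isolated) | CCC(=O)c1c(OCc2ccccc2)c(C/C=C(OCc2ccccc2)/C=C=O)c(OC)c(C)c1OCc1ccccc1 | intermediate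
25 | rac-4-[(1Z)-3-ArB-1-(benzyloxy)prop-1-en-1-yl]-2-methyl-3-(triisopropylsilyloxy)cyclobut-2-en-1-one (not isolated) | CCC(=O)c1c(OCc2ccccc2)c(C/C=C(OCc2ccccc2)/[C@H]2C(=O)C(C)=C2O[Si](C(C)C)(C(C)C)C(C)C)c(OC)c(C)c1OCc1ccccc1 | intermediate
26 | (3E,5Z)-7-ArB-5-(benzyloxy)-2-methyl-3-(triisopropylsilyloxy)hepta-1,3,5-trien-1-one, dienylketene (not isolated) | CCC(=O)c1c(OCc2ccccc2)c(C/C=C(OCc2ccccc2)/C=C(O[Si](C(C)C)(C(C)C)C(C)C)\C(C)=C=O)c(OC)c(C)c1OCc1ccccc1 | intermediate
27 | rac-6-(ArB-methyl)-5-(benzyloxy)-2-methyl-3-(triisopropylsilyloxy)cyclohexa-2,4-dien-1-one (not isolated) | CCC(=O)c1c(OCc2ccccc2)c(C[C@H]2C(=O)C(C)=C(O[Si](C(C)C)(C(C)C)C(C)C)C=C2OCc2ccccc2)c(OC)c(C)c1OCc1ccccc1 | intermediate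
28 | 2-(ArB-methyl)-3-(benzyloxy)-6-methyl-5-(triisopropylsilyloxy)phenol | CCC(=O)c1c(OCc2ccccc2)c(Cc2c(O)c(C)c(O[Si](C(C)C)(C(C)C)C(C)C)cc2OCc2ccccc2)c(OC)c(C)c1OCc1ccccc1 | intermediate
29 | 4-(ArB-methyl)-5-(benzyloxy)-2-methylbenzene-1,3-diol | CCC(=O)c1c(OCc2ccccc2)c(Cc2c(O)c(C)c(O)cc2OCc2ccccc2)c(OC)c(C)c1OCc1ccccc1 | intermediate
30 | butanoyl chloride | CCCC(=O)Cl | starting material
31 | 1-[3-(ArB-methyl)-2-(benzyloxy)-4,6-dihydroxy-5-methylphenyl]butan-1-one | CCCC(=O)c1c(O)c(C)c(O)c(Cc2c(OCc3ccccc3)c(C(=O)CC)c(OCc3ccccc3)c(C)c2OC)c1OCc1ccccc1 | intermediate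
32 | 1-[3-[(2,4-dihydroxy-6-methoxy-5-methyl-3-propanoylphenyl)methyl]-2,4,6-trihydroxy-5-methylphenyl]butan-1-one | CCCC(=O)c1c(O)c(C)c(O)c(Cc2c(O)c(C(=O)CC)c(O)c(C)c2OC)c1O | target

Total step count: 12 (steps 6 and 8 prepare the two alkynes). Longest linear sequence: 10 steps (steps 1–5, 7, 9, 10, 11, 12).

Steps most likely to fail

1. Step 9 (benzannulation). The vinylketene may be consumed by self-condensation or by acylating the product phenol, or the cascade may stall at the vinylcyclobutenone, faster than productive addition to the ynol ether. The fallback is a classical acid-catalysed union of two preformed rings; it sets out from aldehyde 7 and triol 1 and comes back to the route at target 32. Aldehyde 7 is reduced chemoselectively with NaBH4 (MeOH/THF, 0 °C; the ketone between two benzyloxy groups is too hindered to compete) to [2,4-bis(benzyloxy)-6-methoxy-5-methyl-3-propanoylphenyl]methanol F1. Triol 1 is acylated with butanoyl chloride 30 (AlCl3, PhNO2/CH2Cl2) to 1-(2,4,6-trihydroxy-3-methylphenyl)butan-1-one F2. Friedel–Crafts benzylation of the single free ring carbon of F2 by F1 (cat. BF3·OEt2, dioxane/CH2Cl2, 0 °C) should give 1-[3-(ArB-methyl)-2,4,6-trihydroxy-5-methylphenyl]butan-1-one F3, and hydrogenolysis under the conditions of step 12 should give 32.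

2. Step 7 (ketene–alkynyl ether cycloaddition). Dimerisation or oligomerisation of the monosubstituted ketene, destruction of the acid-sensitive alkynyl ether by amine hydrochloride, or lactonisation of the acid chloride onto an ortho benzyloxy group may outrun the cycloaddition. The fallback uses a more reactive alkyl(chloro)ketene that is less prone to dimerise, followed by reductive dechlorination; it sets out from aldehyde 7 and comes back at 19. Knoevenagel condensation of 7 with 8 and conjugate reduction with Hantzsch ester (diethyl 2,6-dimethyl-1,4-dihydropyridine-3,5-dicarboxylate) at rt give 10, this time isolated. Chlorination with N-chlorosuccinimide should give 5-chloro-5-(ArB-methyl)-2,2-dimethyl-1,3-dioxane-4,6-dione F4. Hydrolysis and decarboxylation in hot aqueous acetic acid should give rac-2-chloro-3-ArB-propanoic acid F5, and (COCl)2 should convert it into rac-2-chloro-3-ArB-propanoyl chloride F6. Et3N in the presence of 16 generates 2-chloro-4-ArB-but-1-en-1-one F7 (the chloroketene), whose [2+2] adduct is rac-3-(benzyloxy)-4-chloro-4-(ArB-methyl)cyclobut-2-en-1-one F8. Zn dust, AcOH and TMEDA in EtOH should remove the chlorine to give 19.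

3. Step 11 (C-butanoylation). The Lewis acid may strip benzyl groups before C-acylation is complete, so that benzyl cations alkylate the free ring A carbon, or it may promote scission of the diarylmethane link. The fallback is a Vilsmeier–Haack-type acylation that needs no metal Lewis acid; it sets out from 29 and comes back at 31. N,N-Dimethylbutanamide and POCl3 (MeCN, 0 → 50 °C) should give N-[1-[3-(ArB-methyl)-2-(benzyloxy)-4,6-dihydroxy-5-methylphenyl]butylidene]-N-methylmethanaminium chloride F9, which warm aqueous NaOAc should hydrolyse to 31.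

Further compounds
F1 | step 9 | [2,4-bis(benzyloxy)-6-methoxy-5-methyl-3-propanoylphenyl]methanol | CCC(=O)c1c(OCc2ccccc2)c(CO)c(OC)c(C)c1OCc1ccccc1
F2 | step 9 | 1-(2,4,6-trihydroxy-3-methylphenyl)butan-1-one | CCCC(=O)c1c(O)cc(O)c(C)c1O
F3 | step 9 | 1-[3-(ArB-methyl)-2,4,6-trihydroxy-5-methylphenyl]butan-1-one | CCCC(=O)c1c(O)c(C)c(O)c(Cc2c(OCc3ccccc3)c(C(=O)CC)c(OCc3ccccc3)c(C)c2OC)c1O
F4 | step 7 | 5-chloro-5-(ArB-methyl)-2,2-dimethyl-1,3-dioxane-4,6-dione | CCC(=O)c1c(OCc2ccccc2)c(CC2(Cl)C(=O)OC(C)(C)OC2=O)c(OC)c(C)c1OCc1ccccc1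
F5 | step 7 | rac-2-chloro-3-ArB-propanoic acid (one enantiomer drawn) | CCC(=O)c1c(OCc2ccccc2)c(C[C@H](Cl)C(=O)O)c(OC)c(C)c1OCc1ccccc1
F6 | step 7 | rac-2-chloro-3-ArB-propanoyl chloride (one enantiomer drawn) | CCC(=O)c1c(OCc2ccccc2)c(C[C@H](Cl)C(=O)Cl)c(OC)c(C)c1OCc1ccccc1
F7 | step 7 | 2-chloro-4-ArB-but-1-en-1-one (chloroketene, formed in the flask) | CCC(=O)c1c(OCc2ccccc2)c(CC(Cl)=C=O)c(OC)c(C)c1OCc1ccccc1
F8 | step 7 | rac-3-(benzyloxy)-4-chloro-4-(ArB-methyl)cyclobut-2-en-1-one (one enantiomer drawn) | CCC(=O)c1c(OCc2ccccc2)c(C[C@]2(Cl)C(=O)C=C2OCc2ccccc2)c(OC)c(C)c1OCc1ccccc1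
F9 | step 11 | N-[1-[3-(ArB-methyl)-2-(benzyloxy)-4,6-dihydroxy-5-methylphenyl]butylidene]-N-methylmethanaminium chloride | CCCC(=[N+](C)C)c1c(O)c(C)c(O)c(Cc2c(OCc3ccccc3)c(C(=O)CC)c(OCc3ccccc3)c(C)c2OC)c1OCc1ccccc1.[Cl-]
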